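Numbering used throughout (target numbering): C1 = CMe2, C2 = CHBr, C3 = ring carbon of the exocyclic alkene, C4 = allylic CHCl, C5 = CH2, C6 = CHCl next to C1, C7 = vinylic CH, C8 = CH2Br. The target is (2S,4S,6S)-2-bromo-3-[(Z)-2-bromoethylidene]-4,6-dichloro-1,1-dimethylcyclohexane (15).

## The problem

The target 15 is a single cyclohexane ring (C1–C6) without any oxygen handle: a quaternary C1 flanked by two secondary halides (C2–Br, C6–Cl), an exocyclic (Z)-2-bromoethylidene group on C3, and a second chlorine on C4. The three stereocentres are 1,3,5-related and all S: Br at C2 and Cl at C6 are cis, Cl at C4 is trans to both, so in the chair with C2–Br and C6–Cl equatorial, C4–Cl is axial. C2 and C6 are neopentyl, so neither halogen can be put in by SN2 displacement with inversion. C2 and C4 are allylic, so both can ionise or react SN2' once the alkene is present. The alkene geometry is contra-steric: CH2Br lies syn to C2, the side that carries an equatorial bromine next to the quaternary carbon, so olefinations or allylic transpositions under steric or thermodynamic control should give the E isomer. Relative control must therefore come from events whose transition states do not feel this A(1,3) strain, and absolute control from one stereocentre, most simply C4–Cl, the only halide carbon that is not neopentyl. The feature that makes the key step possible is the C6(Cl)–C1(Me2)–C2(Br) triad inside the six-membered ring, with C3 at the oxidation level of a carbonyl carbon: C6–Cl/C1 is the retron of a chloriranium ion on a prenyl alkene, C1–C2 is the bond made when a brominated enol carbon opens that ion, and C3 is the enol (later ketone) carbon. The α-carbonyl and allylic halides of the intermediates will not survive strong base, nucleophilic amines, hydride reagents or warm free bromide.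

## Retrosynthesis

**15 ⇒ 14.** The last bonds made are two C–H bonds, C7–H and C8–H; removing H2 from C7/C8 gives the exocyclic bromoallene 14. This is preferred to ending with a C–Br bond or an olefination at C3, which would both place CH2Br away from the equatorial C2–Br. In 14 the C3=C7=C8 unit is linear, so the geometry problem is gone. The forward step must deliver H2 syn, in the ring plane, from the C4 side (equatorial H; C4–Cl axial) and not from the C2 side (equatorial Br), without cleaving C–Br.

**14 ⇒ 12 ⇒ 10 + 11.** C8–Br and C3–O are exchanged by an anti SN2' displacement on the tertiary propargylic mesylate 13 of alcohol 12. The C3–C7 bond is then cut to ketone 10 and ethynylmagnesium bromide 11. Bromide enters at the unhindered alkyne terminus, and the carbinol configuration of 12 is irrelevant because C3 becomes trigonal. A vinyl or allyl nucleophile in place of 11 would bring back the geometry problem. Ketone 10 has eight carbons, all three stereocentres and no alkene. The forward steps need 1,2-addition to an α,α'-dihalo ketone without enolisation or epoxide closure.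

**10 ⇒ 8 (key disconnection).** C1–C2 and C6–Cl are cut together and the C3 ketone becomes an enol acetate, which opens the ring to the (Z)-β-bromo enol acetate 8. This is the only cut that makes both neopentyl C–halogen centres without substitution at a neopentyl carbon and sets their cis relationship in one chair transition state. Cuts at C3–C4 or C4–C5 would leave both neopentyl halides to be made in an open chain. The precursor has one stereocentre, no ring and no quaternary carbon. The forward reaction needs Cl+ to go to the prenyl alkene and not to the enol acetate, a chair closure, a Z enol geometry, and relay from C4.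

**8 ⇒ 6 ⇒ 5 ⇒ 2 + 3.** The enol acetate is cut at O–acetyl to the bromoenolate 7, which comes from dibromo ketone 6 by loss of one bromine. Ketone 6 comes from alcohol 5, and the C2–C3 bond of 5 is cut to aldehyde 2 and dibromomethyllithium 4 (from dibromomethane 3). Enolising a bromomethyl ketone would be regiochemically ambiguous and would endanger the C4 stereocentre; the gem-dibromide makes enolate formation regiospecific and base-free at C4. The forward steps need a Z enolate and no epimerisation at C4.

**2 ⇒ 1.** The C4–Cl bond is cut to 5-methylhex-4-enal 1. C4 is the α-carbon of an aldehyde, so enamine catalysis can set it; this is the single catalyst-made stereocentre, from which C2, C6 and the alkene geometry are relayed.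

## Roads not taken

**Alternative 1:** The most obvious plan cuts all four C–halogen bonds back to C–O, giving tetraol A1 on a preformed ring, with exhaustive Appel-type deoxyhalogenation (inversion) as the forward key step. C2 and C6 are neopentyl, so SN2 there should lose to Wagner–Meerwein shift and elimination. C2 and C4 are allylic, so activation invites SN2' and ionisation. A1 also needs four oxygen stereo-elements, protecting groups and the same Z alkene, so it is longer and solves none of the hard points. The chosen plan makes no C–halogen bond by substitution at a ring carbon.

**Alternative 2:** The biomimetic plan cuts C1–C2, C6–Cl and C8–Br at once: chloriranium-initiated cyclisation of bromotriene A2, with the exocyclic allyl cation captured by bromide at C8. For equatorial bromine the vinyl bromide must have Br cis to the vinyl group, and then the diene can react only s-trans (s-cis clashes with Br). The allyl cation therefore carries C8 on the C4 side and gives the E isomer A3, not the target. In addition the bromodiene is a poor nucleophile, the cation is flanked by two C–halogen bonds, and chloride competes with bromide in the capture. The chosen plan keeps the chair argument of this route but replaces the diene by an enol ester and sets the geometry separately, by hydrogen delivery.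

**Alternative 3:** A ketone at C4 would control the geometry: bromide SN2' (conjugate addition–elimination) on the Morita–Baylis–Hillman-type adduct A4 gives the 2-alkylidene-3-bromo ketone A5, whose enone geometry (CH2 anti to C=O, hence syn to C2) is the right one. The ketone would then be converted to C4–Cl by reduction and inversion. But in A5 the alkylidene forces C2–Br axial, and axial entry of bromide anti to the C6 substituent gives the trans-2,6 isomer under both kinetic and thermodynamic control. Inversion at neopentyl C6, whose rear side is blocked by the axial bromine, is not feasible. The chosen plan sets the cis-2,6 pair in a chair ring closure, where both halogens are equatorial and no alkylidene is present yet.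

Key step: step 5

Assumption: 5-methylhex-4-enal (1), dibromomethane (3) and ethynylmagnesium bromide solution (11) are taken as catalogue chemicals.

## Route

Step 1
Reactants: 1 5-methylhex-4-enal
Product: 2 (S)-2-chloro-5-methylhex-4-enal
Conditions: NCS, trans-2,5-diphenylpyrrolidine (10 mol %, the enantiomer that gives the S aldehyde), CH2Cl2, 0 °C; pentane filtration, used at once
Reagents that add atoms: N-chlorosuccinimide, O=C1CCC(=O)N1Cl
Why: Organocatalytic α-chlorination of an aldehyde: the C2-symmetric pyrrolidine forms the enamine of 1 and shields one face, so NCS chlorinates the future C4 enantioselectively, while the isolated trisubstituted alkene is far less nucleophilic than the enamine. The product is used at once because α-chloro aldehydes racemise on standing.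

Step 2
Reactants: 2 (S)-2-chloro-5-methylhex-4-enal; 3 dibromomethane
Product: 5 (3S)-1,1-dibromo-3-chloro-6-methylhept-5-en-2-ol (C2 epimers), via dibromomethyllithium 4 (not isolated)
Conditions: 3, LiN(i-Pr)2, THF, −95 °C; then 2, −95 to −78 °C; AcOH quench at −78 °C
Reagents that add atoms: none
Why: 1,2-Addition of the carbenoid LiCHBr2 to the aldehyde at very low temperature should outrun enolisation, and the cold acidic quench prevents Darzens-type closure of the β-halo alkoxide. The new carbinol centre is destroyed in step 3, so its configuration does not matter.

Step 3
Reactants: 5 (3S)-1,1-dibromo-3-chloro-6-methylhept-5-en-2-ol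
Product: 6 (S)-1,1-dibromo-3-chloro-6-methylhept-5-en-2-one
Conditions: Dess–Martin periodinane, NaHCO3, CH2Cl2, 0 °C
Reagents that add atoms: none
Why: Buffered Dess–Martin oxidation of a secondary alcohol. In 6 the CHBr2 hydrogen is by far the most acidic, so any enolisation occurs away from the chlorine-bearing stereocentre.

Step 4
Reactants: 6 (S)-1,1-dibromo-3-chloro-6-methylhept-5-en-2-one
Product: 8 (1Z,3S)-1-bromo-3-chloro-6-methylhepta-1,5-dien-2-yl acetate, via chloromagnesium (Z)-bromoenolate 7 (not isolated)
Conditions: i-PrMgCl, THF, −78 °C; then Ac2O, −78 to −20 °C
Reagents that add atoms: acetic anhydride, CC(=O)OC(C)=O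
Why: Halophilic attack of the Grignard reagent on the α,α-dibromo ketone (bromine–magnesium exchange) forms the enolate regiospecifically on the bromomethylene side without touching the C–H next to chlorine. A(1,3) strain with the branched CHCl substituent should place Br cis to oxygen (Z enolate), and O-acetylation (enolate trapping as enol acetate) fixes that geometry.

Step 5
Reactants: 8 (1Z,3S)-1-bromo-3-chloro-6-methylhepta-1,5-dien-2-yl acetate
Product: 10 (2S,4S,6S)-2-bromo-4,6-dichloro-3,3-dimethylcyclohexan-1-one, via O-acetyl oxocarbenium ion 9 (not isolated)
Conditions: Et2SCl·SbCl6 (1.1 equiv), MeNO2, −25 °C; aq NaHCO3/Na2SO3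
Reagents that add atoms: chlorodiethylsulfonium hexachloroantimonate, CC[S+](Cl)CC.Cl[Sb-](Cl)(Cl)(Cl)(Cl)Cl
Why: Proposed new method: chloriranium-initiated cation–π cyclisation is known for polyenes terminated by arenes and alkenes, whereas here the terminator is a (Z)-β-bromo enol acetate, argued as follows. Cl+ from the sulfonium salt adds to the trisubstituted alkene, the most nucleophilic π bond (the enol acetate is deactivated by Br, by the ester and by the allylic C–Cl), and the brominated enol carbon C2 opens the chloriranium ion at its tertiary carbon C1 anti to chlorine. The six-membered ring closes 6-endo with respect to both the chloriranium ion and the enol double bond, through a chair. Anti opening makes C6–Cl equatorial; the Z enol geometry (Br anti to C4 across the double bond) makes C2–Br equatorial and hence cis to C6–Cl; allylic strain between the in-plane acetoxy group and the C4 substituents puts C4–H in the plane and C4–Cl axial, which selects the chair and the alkene face and so sets C2 and C6 relative to the one catalyst-made stereocentre. Chlorine transfer from sulfur is expected to be reversible while Et2S is present, so a mismatched chloriranium ion can revert. The O-acetyl oxocarbenium ion 9 loses its acetyl group to chloride to give ketone 10, in which equatorial Br with axial C4–Cl should also be the favoured arrangement, so the new centres should not epimerise. The closest known reactions are bromonium- and mercury-induced cyclisations terminated by enol derivatives.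

Step 6
Reactants: 10 (2S,4S,6S)-2-bromo-4,6-dichloro-3,3-dimethylcyclohexan-1-one; 11 ethynylmagnesium bromide
Product: 12 (2S,4S,6S)-2-bromo-4,6-dichloro-1-ethynyl-3,3-dimethylcyclohexan-1-ol (C1 epimers)
Conditions: 11, CeCl3, THF, −78 °C; AcOH quench at −78 °C
Reagents that add atoms: none
Why: Organocerium-mediated 1,2-addition of an acetylide to an enolisable α-halo ketone; the low basicity suppresses enolisation and halohydrin-to-epoxide closure. Either face may be attacked, since the carbinol carbon becomes sp2 in step 7 and both epimers converge.

Step 7
Reactants: 12 (2S,4S,6S)-2-bromo-4,6-dichloro-1-ethynyl-3,3-dimethylcyclohexan-1-ol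
Product: 14 (2S,4S,6S)-2-bromo-3-(2-bromoethenylidene)-4,6-dichloro-1,1-dimethylcyclohexane (allene-axis diastereomers), via tertiary propargylic mesylate 13 (not isolated)
Conditions: MsCl, Et3N, CH2Cl2, −40 °C; then LiCuBr2 (LiBr, CuBr), THF, −40 to 0 °C
Reagents that add atoms: lithium dibromocuprate LiCuBr2, [Li+].Br[Cu-]Br
Why: Sulfonylation through sulfene tolerates the hindered tertiary alcohol, and the bromocuprate then attacks the unhindered alkyne terminus in an anti SN2' displacement (propargylic sulfonate to bromoallene). The two allene diastereomers that arise from the carbinol epimers converge in step 8.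

Step 8
Reactants: 14 (2S,4S,6S)-2-bromo-3-(2-bromoethenylidene)-4,6-dichloro-1,1-dimethylcyclohexane
Product: 15 (2S,4S,6S)-2-bromo-3-[(Z)-2-bromoethylidene]-4,6-dichloro-1,1-dimethylcyclohexane
Conditions: KO2CN=NCO2K, AcOH, CH2Cl2, 0 °C to rt
Reagents that add atoms: none
Why: Proposed new method: diimide is known to transfer H2 to the less substituted double bond of allenes from the less hindered side and to reduce 1-haloalkynes without C–halogen cleavage, but a 1-bromoallene has not been used; the C7=C8 π lobes lie in the ring plane, where the C2 side is blocked by the equatorial bromine and the C4 side offers only an equatorial hydrogen (C4–Cl is axial), so concerted syn delivery should come from the C4 side, place H7 cis to C4 and swing CH2Br syn to C2, giving the Z alkene under kinetic control. The internal π bond is shielded on both ring faces (axial Cl at C4, axial methyl at C1) and the product alkene is trisubstituted, so over-reduction should be slow.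

## Compound list

1 | 5-methylhex-4-enal | CC(C)=CCCC=O | starting material
2 | (S)-2-chloro-5-methylhex-4-enal | O=C[C@@H](Cl)CC=C(C)C | intermediate
3 | dibromomethane | BrCBr | starting material
4 | dibromomethyllithium | [Li]C(Br)Br | intermediate (not isolated)
5 | (3S)-1,1-dibromo-3-chloro-6-methylhept-5-en-2-ol (both C2 epimers) | BrC(Br)C(O)[C@@H](Cl)CC=C(C)C | intermediate
6 | (S)-1,1-dibromo-3-chloro-6-methylhept-5-en-2-one | BrC(Br)C(=O)[C@@H](Cl)CC=C(C)C | intermediate
7 | chloromagnesium (1Z,3S)-1-bromo-3-chloro-6-methylhepta-1,5-dien-2-olate | Br/C=C(\O[Mg]Cl)[C@@H](Cl)CC=C(C)C | intermediate (not isolated)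
8 | (1Z,3S)-1-bromo-3-chloro-6-methylhepta-1,5-dien-2-yl acetate | Br/C=C(\OC(C)=O)[C@@H](Cl)CC=C(C)C | intermediate
9 | O-acetyl oxocarbenium ion of ketone 10 (hexachloroantimonate) | CC1(C)[C@H](Br)C(=[O+]C(C)=O)[C@@H](Cl)C[C@@H]1Cl | intermediate (not isolated)
10 | (2S,4S,6S)-2-bromo-4,6-dichloro-3,3-dimethylcyclohexan-1-one | CC1(C)[C@H](Br)C(=O)[C@@H](Cl)C[C@@H]1Cl | intermediate
11 | ethynylmagnesium bromide | C#C[Mg]Br | starting material
12 | (2S,4S,6S)-2-bromo-4,6-dichloro-1-ethynyl-3,3-dimethylcyclohexan-1-ol (both C1 epimers) | CC1(C)[C@H](Br)C(O)(C#C)[C@@H](Cl)C[C@@H]1Cl | intermediate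
13 | (2S,4S,6S)-2-bromo-4,6-dichloro-1-ethynyl-3,3-dimethylcyclohexyl methanesulfonate (both C1 epimers) | CC1(C)[C@H](Br)C(OS(C)(=O)=O)(C#C)[C@@H](Cl)C[C@@H]1Cl | intermediate (not isolated)
14 | (2S,4S,6S)-2-bromo-3-(2-bromoethenylidene)-4,6-dichloro-1,1-dimethylcyclohexane (both allene-axis diastereomers) | CC1(C)[C@H](Br)C(=C=CBr)[C@@H](Cl)C[C@@H]1Cl | intermediate
15 | (2S,4S,6S)-2-bromo-3-[(Z)-2-bromoethylidene]-4,6-dichloro-1,1-dimethylcyclohexane | CC1(C)[C@H](Br)/C(=C\CBr)[C@@H](Cl)C[C@@H]1Cl | target

## Step count and least certain steps

Total steps: 8. Longest linear sequence: 8 (from 1).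

**Step 5 (key step, carries the new-method label).** Three things are most likely to go wrong:
- The chloriranium ion may be intercepted before ring closure, by proton loss to an allylic chloride or by chloride capture, because the brominated, ester-deactivated enol carbon is a weak nucleophile.
- Facial discrimination at the remote alkene may be poor if chlorine transfer is not reversible, which would send part of the material through the chair with C4–Cl equatorial.
- The Lewis acid released may ionise the allylic C4–Cl bond or epimerise the α-halo ketone.

Fallback with known chemistry, from 8 back to 10: mercury-induced cyclisation with Hg(OTf)2·PhNMe2, a divalent mercury electrophile that closes polyenes onto enol derivatives through the same chair, then brine, should give the equatorial organomercurial [(1S,3S,5S)-3-bromo-5-chloro-2,2-dimethyl-4-oxocyclohexyl]mercury chloride F1. Halogenolysis of the C–Hg bond with Cl2 in pyridine (polar SE2 course, retention) then gives 10. This separates ring closure from C–Cl bond formation.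

**Step 8 (carries the new-method label).** Diimide may react sluggishly with the halogenated cumulene, attack the internal π bond, or show poor side selectivity in the ring plane; acetate could also substitute the allylic bromide of the product. Fallback with known chemistry, from 12 to 15, without the bromoallene:
- acetylation (Ac2O, DMAP) to the propargylic acetate (2S,4S,6S)-2-bromo-4,6-dichloro-1-ethynyl-3,3-dimethylcyclohexyl acetate F2;
- AgBF4-catalysed Saucy–Marbet 1,3-acyloxy shift to the allenyl acetate 2-[(2S,4S,6S)-2-bromo-4,6-dichloro-3,3-dimethylcyclohexylidene]ethenyl acetate F3;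
- K2CO3/MeOH at −20 °C, where the allenolate should be protonated in the ring plane from the same open C4 side, to the enal (Z)-2-[(2S,4S,6S)-2-bromo-4,6-dichloro-3,3-dimethylcyclohexylidene]acetaldehyde F4;
- immediate Luche reduction (NaBH4, CeCl3) to the allylic alcohol (Z)-2-[(2S,4S,6S)-2-bromo-4,6-dichloro-3,3-dimethylcyclohexylidene]ethanol F5;
- Appel bromination (PPh3, CBr4) at the primary allylic carbon to 15.

**Step 4.** The Grignard reagent may deprotonate the acidic CHBr2 group instead of attacking bromine, the enolate may form with the E geometry (which would put bromine axial in step 5), or acylation may occur on carbon. Fallback, from 6 back to 10, without an organometallic base: a Perkow reaction of 6 with P(OMe)3 gives, regiospecifically and with halogen cis to oxygen as usual for dihalomethyl ketones, the enol phosphate (1Z,3S)-1-bromo-3-chloro-6-methylhepta-1,5-dien-2-yl dimethyl phosphate F6. This is cyclised under the conditions of step 5, the phosphoryl group leaving as the acetyl group does, to rejoin the route at 10.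

**Step 7.** Sulfonylation of the hindered tertiary alcohol may fail, the sulfonate may ionise with participation of the anti-periplanar C4–Cl (1,2-chlorine shift), or bromide may substitute instead of adding at the terminus. Fallback, from 12 directly to 14 with no sulfonate: the classical CuBr/HBr/NH4Br conversion of free tertiary ethynyl carbinols into bromoallenes, in which the copper–alkyne complex delivers bromide to the terminus as the protonated hydroxyl leaves; it makes no new compound (F0).

## Further compounds

F1 | step 5 | [(1S,3S,5S)-3-bromo-5-chloro-2,2-dimethyl-4-oxocyclohexyl]mercury chloride | CC1(C)[C@H](Br)C(=O)[C@@H](Cl)C[C@@H]1[Hg]Cl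
F2 | step 8 | (2S,4S,6S)-2-bromo-4,6-dichloro-1-ethynyl-3,3-dimethylcyclohexyl acetate (both C1 epimers) | CC1(C)[C@H](Br)C(OC(C)=O)(C#C)[C@@H](Cl)C[C@@H]1Cl
F3 | step 8 | 2-[(2S,4S,6S)-2-bromo-4,6-dichloro-3,3-dimethylcyclohexylidene]ethenyl acetate (both allene-axis diastereomers) | CC1(C)[C@H](Br)C(=C=COC(C)=O)[C@@H](Cl)C[C@@H]1Cl
F4 | step 8 | (Z)-2-[(2S,4S,6S)-2-bromo-4,6-dichloro-3,3-dimethylcyclohexylidene]acetaldehyde | CC1(C)[C@H](Br)/C(=C\C=O)[C@@H](Cl)C[C@@H]1Cl
F5 | step 8 | (Z)-2-[(2S,4S,6S)-2-bromo-4,6-dichloro-3,3-dimethylcyclohexylidene]ethanol | CC1(C)[C@H](Br)/C(=C\CO)[C@@H](Cl)C[C@@H]1Cl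
F6 | step 4 | (1Z,3S)-1-bromo-3-chloro-6-methylhepta-1,5-dien-2-yl dimethyl phosphate | Br/C=C(\OP(=O)(OC)OC)[C@@H](Cl)CC=C(C)C
F0 | step 7 | none | none
A1 | alternative 1 | (1R,3R,5R,Z)-4-(2-hydroxyethylidene)-2,2-dimethylcyclohexane-1,3,5-triol (each carbinol centre of opposite spatial sense to the C–halogen centre it would become) | CC1(C)[C@@H](O)/C(=C\CO)[C@H](O)C[C@H]1O
A2 | alternative 2 | (1E,3S)-1-bromo-3-chloro-2-ethenyl-6-methylhepta-1,5-diene | Br/C=C(\C=C)[C@@H](Cl)CC=C(C)C
A3 | alternative 2 | (2S,4S,6S)-2-bromo-3-[(E)-2-bromoethylidene]-4,6-dichloro-1,1-dimethylcyclohexane | CC1(C)[C@H](Br)/C(=C/CBr)[C@@H](Cl)C[C@@H]1Cl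
A4 | alternative 3 | (5S)-5-chloro-2-[1-hydroxy-2-(tert-butyldimethylsilyloxy)ethyl]-4,4-dimethylcyclohex-2-en-1-one (both carbinol epimers) | CC1(C)C=C(C(O)CO[Si](C)(C)C(C)(C)C)C(=O)C[C@@H]1Cl
A5 | alternative 3 | (3S,5S)-3-bromo-5-chloro-2-[(Z)-2-(tert-butyldimethylsilyloxy)ethylidene]-4,4-dimethylcyclohexan-1-one (Br trans to Cl) | CC1(C)[C@@H](Br)/C(=C\CO[Si](C)(C)C(C)(C)C)C(=O)C[C@@H]1Cl
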